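**Retrosynthetic overview**

- Target numbering: ring C1(=O)–C2H=C3H–C4H2–C5(OH)–C6H2, side chain C1'H2–C2'(=O)–C3'…C19' with the Z alkene at C10'=C11'. The route rests on one feature: C5, the only stereocentre, carries two CH2–C=O arms (C6–C1 in the ring, C1'–C2' in the chain) that are the same group at the aldehyde level, and the ring bond C1–C2 joins a carbonyl carbon to a cis-alkene carbon.
- Endgame disconnections: the O–Si bond at C5, the two carbonyl groups back to carbinols, and C2'–C3' (a C17 (Z)-alkenyl Grignard reagent added to the free CH2CHO arm).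
- Key disconnection: ring bond C1–C2, by nickel/chromium-mediated addition of a (Z)-alkenyl iodide to one of two enantiotopic aldehyde arms on a silylated, prochiral carbinol carbon. This closes the only ring (the cyclohexene) and sets C5.
- The dialdehyde comes from dimethyl 3-oxopentanedioate and propargyl bromide (C4–C5 bond); the C17 chain comes from 1-decyne and 1,7-dibromoheptane.

Key step: step 6

Assumption: the sense of induction of the sulfonamide–oxazoline ligand in this ring closure cannot be predicted from its intermolecular uses; the route is written with the (S)-valine-derived ligand delivering the (5R)-carbinol of 9, and the (R)-ligand is used if the opposite sense is found.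

**Route**

Step 1
Reactants: 1 dimethyl 3-oxopentanedioate; 2 propargyl bromide (3-bromoprop-1-yne)
Product: 3 dimethyl 3-hydroxy-3-(prop-2-yn-1-yl)pentanedioate
Conditions: In powder (1.5 equiv), 2 (2 equiv), THF/H2O 1:1, rt; 1 M HCl work-up
Reagents that add atoms: none
Why: Barbier-type indium-mediated propargylation, in which the allenylindium formed in the flask adds through its γ-carbon to the ketone of the β-keto diester to give the homopropargylic tertiary alcohol, while the aqueous organoindium tolerates the acidic C–H bonds and leaves the esters alone.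

Step 2
Reactants: 3 dimethyl 3-hydroxy-3-(prop-2-yn-1-yl)pentanedioate
Product: 4 dimethyl 3-(prop-2-yn-1-yl)-3-(triethylsilyloxy)pentanedioate
Conditions: Et3SiOTf (1.5 equiv), 2,6-lutidine (3 equiv), CH2Cl2, −78 → 0 °C
Reagents that add atoms: triethylsilyl trifluoromethanesulfonate, CC[Si](CC)(CC)OS(=O)(=O)C(F)(F)F
Why: Silylation of a hindered tertiary alcohol with a silyl triflate and a non-nucleophilic base, conditions too mild to cause retro-aldol cleavage of the β-hydroxy diester.

Step 3
Reactants: 4 dimethyl 3-(prop-2-yn-1-yl)-3-(triethylsilyloxy)pentanedioate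
Product: 5 dimethyl 3-(3-iodoprop-2-yn-1-yl)-3-(triethylsilyloxy)pentanedioate
Conditions: N-iodosuccinimide (1.2 equiv), AgNO3 (0.1 equiv), acetone, rt, dark
Reagents that add atoms: N-iodosuccinimide, O=C1CCC(=O)N1I
Why: Silver-catalysed electrophilic iodination of the terminal alkyne through the silver acetylide, which leaves the esters and the silyl ether untouched.

Step 4
Reactants: 5 dimethyl 3-(3-iodoprop-2-yn-1-yl)-3-(triethylsilyloxy)pentanedioate
Product: 6 dimethyl 3-[(Z)-3-iodoprop-2-en-1-yl]-3-(triethylsilyloxy)pentanedioate
Conditions: 2-nitrobenzenesulfonylhydrazide (2.5 equiv), Et3N, THF/i-PrOH 1:1, rt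
Reagents that add atoms: none
Why: Diimide reduction, in which concerted syn delivery of two hydrogens to the iodoalkyne gives the (Z)-iodoalkene, and the C–I bond, esters and silyl ether are inert to diimide.

Step 5
Reactants: 6 dimethyl 3-[(Z)-3-iodoprop-2-en-1-yl]-3-(triethylsilyloxy)pentanedioate
Product: 7 3-[(Z)-3-iodoprop-2-en-1-yl]-3-(triethylsilyloxy)pentanedial
Conditions: i-Bu2AlH (2.2 equiv), CH2Cl2, −78 °C; MeOH, then aq. potassium sodium tartrate; used crude
Reagents that add atoms: none
Why: Partial ester reduction with i-Bu2AlH, in which the tetrahedral aluminium hemiacetals of both arms, stabilised at −78 °C by the β-silyloxy oxygen and the neighbouring quaternary carbon, survive until the quench and release the dialdehyde.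

Step 6
Reactants: 7 3-[(Z)-3-iodoprop-2-en-1-yl]-3-(triethylsilyloxy)pentanedial
Product: 9 2-[(1S,5R)-5-hydroxy-1-(triethylsilyloxy)cyclohex-3-en-1-yl]acetaldehyde, via vinylchromium dichloride 8 (not isolated)
Conditions: CrCl2 (4 equiv), (S)-N-[2-(4-isopropyl-4,5-dihydro-1,3-oxazol-2-yl)-6-methylphenyl]methanesulfonamide (4.4 equiv), Et3N (4.4 equiv), THF, rt; NiCl2 (0.2 equiv); 7 added slowly (final 0.005 M), rt; aq. ethylenediamine work-up
Reagents that add atoms: none
Why: Proposed new method: the C–I bond of 7 adds oxidatively to zerovalent nickel (made from NiCl2 by CrCl2) with retention of the Z geometry, the alkenyl group passes to trivalent chromium to give 8, and the alkenylchromium carbon C2 adds to the carbonyl carbon of one CH2CHO arm through a chromium-bridged half-chair, a 6-exo-trig closure that forms C1–C2 and the cyclohexene ring (target numbering). The closest known reactions are the ligand-free intramolecular Nozaki–Hiyama–Kishi closure of (Z)-iodoalkenyl aldehydes and the intermolecular asymmetric alkenylchromium addition under sulfonamide–oxazoline ligands; what is new is that the reagent has to choose between two enantiotopic aldehyde groups on one carbon. The carbinol centre (C1 of the target, C5 in the name of 9) is set by the chiral ligand on chromium, which fixes the carbonyl face that is attacked. The quaternary centre (C5 of the target, C1 in the name of 9) is set by relay: the carbonyl oxygen must lie pseudo-equatorial to stay on the chromium in the alkene plane at C2, and the small silyloxy group should take the axial site and the spectator CH2CHO arm the equatorial site, so each carbonyl face is matched with one arm and the hydroxyl should come out trans to the silyloxy group. The step therefore needs arm selectivity, which is the product of ligand face control and this axial/equatorial preference, and mono-addition, which is secured because each molecule holds one C–I bond, the preset Z alkene allows only the six-membered ring to close, and the non-basic organochromium neither enolises the β-silyloxy aldehydes nor attacks the second aldehyde once the iodide is spent (high dilution suppresses intermolecular coupling).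

Step 7
Reactants: 10 1-decyne; 11 1,7-dibromoheptane
Product: 13 1-bromoheptadec-8-yne, via lithium dec-1-yn-1-ide 12 (not isolated)
Conditions: n-BuLi (1.0 equiv), THF, −78 → 0 °C; 11 (3 equiv), DMPU, 0 °C → rt
Reagents that add atoms: none
Why: SN2 alkylation of a lithium acetylide with a primary dibromide, used in excess so that mono-substitution dominates.

Step 8
Reactants: 13 1-bromoheptadec-8-yne
Product: 14 (Z)-1-bromoheptadec-8-ene
Conditions: H2 (1 atm), Pd/CaCO3 poisoned with Pb(OAc)2 (Lindlar catalyst), quinoline, hexane, rt
Reagents that add atoms: none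
Why: Lindlar semi-hydrogenation, in which syn addition of hydrogen on the poisoned palladium surface gives the Z alkene and the primary C–Br bond is not reduced.

Step 9
Reactants: 9 2-[(1S,5R)-5-hydroxy-1-(triethylsilyloxy)cyclohex-3-en-1-yl]acetaldehyde; 14 (Z)-1-bromoheptadec-8-ene
Product: 16 (10Z)-1-[(1R,5R)-5-hydroxy-1-(triethylsilyloxy)cyclohex-3-en-1-yl]nonadec-10-en-2-ol (mixture of epimers at C2 of the chain), via (Z)-heptadec-8-enylmagnesium bromide 15 (not isolated)
Conditions: 14, Mg turnings, THF, rt → 40 °C; 15 (3.5 equiv) added to 9, THF, −78 → −20 °C; aq. NH4Cl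
Reagents that add atoms: none
Why: Grignard addition to the aldehyde, in which one equivalent is consumed by the free hydroxyl (9 can sit partly as the ring–chain lactol tautomer because hydroxyl and CH2CHO arm are cis, and its magnesium salt reopens), further reagent adds at low temperature faster than it enolises, and the new carbinol forms as an epimer mixture that is oxidised in the next step.

Step 10
Reactants: 16 (10Z)-1-[(1R,5R)-5-hydroxy-1-(triethylsilyloxy)cyclohex-3-en-1-yl]nonadec-10-en-2-ol
Product: 17 (5R)-5-[(10Z)-2-oxononadec-10-en-1-yl]-5-(triethylsilyloxy)cyclohex-2-en-1-one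
Conditions: Dess–Martin periodinane (3 equiv), NaHCO3, CH2Cl2, 0 °C → rt
Reagents that add atoms: none
Why: Dess–Martin oxidation of both secondary alcohols (allylic and aliphatic) under buffered, non-basic conditions that keep the tertiary silyl ether and do not trigger β-elimination, so both carbinol stereocentres vanish and the quaternary centre is untouched.

Step 11
Reactants: 17 (5R)-5-[(10Z)-2-oxononadec-10-en-1-yl]-5-(triethylsilyloxy)cyclohex-2-en-1-one
Product: 18 (5R)-5-hydroxy-5-[(10Z)-2-oxononadec-10-en-1-yl]cyclohex-2-en-1-one (CNP0165051.1)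
Conditions: HF·pyridine, pyridine, THF, 0 °C; cold aq. NaHCO3 quench
Reagents that add atoms: none
Why: Fluoride-mediated cleavage of the tertiary triethylsilyl ether under buffered, weakly acidic conditions at low temperature, chosen so that the β-hydroxy diketone is not dehydrated and aromatised.

**Compound list**

1 | dimethyl 3-oxopentanedioate | COC(=O)CC(=O)CC(=O)OC | starting material
2 | propargyl bromide (3-bromoprop-1-yne) | C#CCBr | starting material
3 | dimethyl 3-hydroxy-3-(prop-2-yn-1-yl)pentanedioate | COC(=O)CC(O)(CC#C)CC(=O)OC | intermediate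
4 | dimethyl 3-(prop-2-yn-1-yl)-3-(triethylsilyloxy)pentanedioate | COC(=O)CC(O[Si](CC)(CC)CC)(CC#C)CC(=O)OC | intermediate
5 | dimethyl 3-(3-iodoprop-2-yn-1-yl)-3-(triethylsilyloxy)pentanedioate | COC(=O)CC(O[Si](CC)(CC)CC)(CC#CI)CC(=O)OC | intermediate
6 | dimethyl 3-[(Z)-3-iodoprop-2-en-1-yl]-3-(triethylsilyloxy)pentanedioate | COC(=O)CC(O[Si](CC)(CC)CC)(C/C=C\I)CC(=O)OC | intermediate
7 | 3-[(Z)-3-iodoprop-2-en-1-yl]-3-(triethylsilyloxy)pentanedial | O=CCC(O[Si](CC)(CC)CC)(CC=O)C/C=C\I | intermediate
8 | [(1Z)-6-oxo-4-(2-oxoethyl)-4-(triethylsilyloxy)hex-1-en-1-yl]chromium dichloride (chiral ligand on chromium not drawn) | O=CCC(O[Si](CC)(CC)CC)(CC=O)C/C=C\[Cr](Cl)Cl | intermediate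
9 | 2-[(1S,5R)-5-hydroxy-1-(triethylsilyloxy)cyclohex-3-en-1-yl]acetaldehyde (hydroxyl trans to silyloxy) | O=CC[C@]1(O[Si](CC)(CC)CC)CC=C[C@H](O)C1 | intermediate
10 | 1-decyne | CCCCCCCCC#C | starting material
11 | 1,7-dibromoheptane | BrCCCCCCCBr | starting material
12 | lithium dec-1-yn-1-ide | CCCCCCCCC#C[Li] | intermediate
13 | 1-bromoheptadec-8-yne | CCCCCCCCC#CCCCCCCCBr | intermediate
14 | (Z)-1-bromoheptadec-8-ene | CCCCCCCC/C=C\CCCCCCCBr | intermediate
15 | (Z)-heptadec-8-enylmagnesium bromide | CCCCCCCC/C=C\CCCCCCC[Mg]Br | intermediate
16 | (10Z)-1-[(1R,5R)-5-hydroxy-1-(triethylsilyloxy)cyclohex-3-en-1-yl]nonadec-10-en-2-ol (mixture of epimers at C2 of the chain) | CCCCCCCC/C=C\CCCCCCCC(O)C[C@]1(O[Si](CC)(CC)CC)CC=C[C@H](O)C1 | intermediate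
17 | (5R)-5-[(10Z)-2-oxononadec-10-en-1-yl]-5-(triethylsilyloxy)cyclohex-2-en-1-one | CCCCCCCC/C=C\CCCCCCCC(=O)C[C@]1(O[Si](CC)(CC)CC)CC=CC(=O)C1 | intermediate
18 | (5R)-5-hydroxy-5-[(10Z)-2-oxononadec-10-en-1-yl]cyclohex-2-en-1-one (CNP0165051.1) | CCCCCCCC/C=C\CCCCCCCC(=O)C[C@]1(O)CC=CC(=O)C1 | target

**Step count**

Total: 11 steps. Longest linear sequence: 9 steps (steps 1–6, then 9–11, from dimethyl 3-oxopentanedioate); the chain bromide takes 2 steps (7, 8).

**Steps most likely to fail**

1. Step 6 (proposed new method). The chromium reagent may not distinguish the two aldehyde arms well enough, through weak ligand face control or a weak axial/equatorial preference at the quaternary carbon; this would show as low enantiomeric purity once the carbinol is oxidised in step 10. Intermolecular coupling and hydride transfer from the chromium alkoxide to the remaining aldehyde are lesser risks.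
Fallback (known reactions only), setting out from 6 and coming back at 9: the two arms are differentiated before the ring is closed. Pig liver esterase in pH 7 phosphate buffer hydrolyses one enantiotopic methyl ester of 6 (enzymatic desymmetrisation of a 3,3-disubstituted glutarate) to (3S)-3-[(Z)-3-iodoprop-2-en-1-yl]-5-methoxy-5-oxo-3-(triethylsilyloxy)pentanoic acid F1. The acid arm is reduced through its mixed anhydride (i-BuOCOCl, N-methylmorpholine, then NaBH4) to methyl (3S)-5-hydroxy-3-[(Z)-3-iodoprop-2-en-1-yl]-3-(triethylsilyloxy)pentanoate F2. This is oxidised at once with Dess–Martin periodinane to methyl (3S)-3-[(Z)-3-iodoprop-2-en-1-yl]-5-oxo-3-(triethylsilyloxy)pentanoate F3. A ligand-free CrCl2/catalytic NiCl2 closure in DMF, which has a single aldehyde to react with, should give methyl 2-[(1S,5R)-5-hydroxy-1-(triethylsilyloxy)cyclohex-3-en-1-yl]acetate F4, and i-Bu2AlH at −78 °C reduces its ester arm to the aldehyde, which is 9. If the esterase delivers the enantiomeric half-ester, the ester arm is reduced instead (LiBH4) and the acid re-esterified (Me3SiCHN2), which leads to the same F2. An epimer of F4 at the carbinol carbon is harmless, since that carbinol is oxidised in step 10.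

2. Step 9. The basic Grignard reagent may enolise the β-silyloxy aldehyde, with subsequent loss of the silyloxy group, or the aldehyde may be released too slowly from its lactol form, so that addition is incomplete.
Fallback, setting out from 14 and 9 and coming back at 16: the bromide 14 is converted by Finkelstein exchange (NaI, acetone) into (Z)-1-iodoheptadec-8-ene F5. F5 is then added to 9 as its alkylchromium reagent (CrCl2, catalytic cobalt phthalocyanine Co(C32H16N8), a divalent cobalt complex, DMF, rt). This alkyl variant of the Nozaki–Hiyama–Kishi reaction is non-basic and aldehyde-selective, tolerates the free hydroxyl, and gives 16 directly.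

3. Step 11. The tertiary β-hydroxyl group may be lost during desilylation (dehydration followed by tautomerisation to a 3-alkylphenol) under the acidic or basic conditions.
Fallback, setting out from 16 and coming back at 18: the silyl ether is removed first, at the diol stage where no carbonyl group is present (Bu4NF, THF), to give (10Z)-1-[(1R,5R)-1,5-dihydroxycyclohex-3-en-1-yl]nonadec-10-en-2-ol F6. The two secondary alcohols of F6 are then oxidised with Dess–Martin periodinane/NaHCO3, which leaves the tertiary alcohol alone, to give 18 directly.

**Further compounds**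

F1 | step 6 | (3S)-3-[(Z)-3-iodoprop-2-en-1-yl]-5-methoxy-5-oxo-3-(triethylsilyloxy)pentanoic acid | COC(=O)C[C@](CC(=O)O)(O[Si](CC)(CC)CC)C/C=C\I
F2 | step 6 | methyl (3S)-5-hydroxy-3-[(Z)-3-iodoprop-2-en-1-yl]-3-(triethylsilyloxy)pentanoate | COC(=O)C[C@](CCO)(O[Si](CC)(CC)CC)C/C=C\I
F3 | step 6 | methyl (3S)-3-[(Z)-3-iodoprop-2-en-1-yl]-5-oxo-3-(triethylsilyloxy)pentanoate | COC(=O)C[C@](CC=O)(O[Si](CC)(CC)CC)C/C=C\I
F4 | step 6 | methyl 2-[(1S,5R)-5-hydroxy-1-(triethylsilyloxy)cyclohex-3-en-1-yl]acetate | COC(=O)C[C@]1(O[Si](CC)(CC)CC)CC=C[C@H](O)C1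
F5 | step 9 | (Z)-1-iodoheptadec-8-ene | CCCCCCCC/C=C\CCCCCCCI
F6 | step 11 | (10Z)-1-[(1R,5R)-1,5-dihydroxycyclohex-3-en-1-yl]nonadec-10-en-2-ol (mixture of epimers at C2 of the chain) | CCCCCCCC/C=C\CCCCCCCC(O)C[C@]1(O)CC=C[C@H](O)C1
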